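We ask whether beta, given twice the time of theta but 0.10 M of solid substrate against 0.025 M, ends ahead in percent of its charge.

| setting | south-east | north-west | beta | theta |
|---|---|---|---|---|
| solid substrate | 0.035 M | 0.16 M | 0.10 M | 0.025 M |
| gas phase | 10 mM (held) | 10 mM (held) | 10 mM (held) | 10 mM (held) |
| catalyst | 68 µM | 68 µM | 68 µM | 68 µM |
| added ligand | 0.28 mM | 0.28 mM | 0.28 mM | 0.28 mM |
| remark | run made earlier | run made earlier |  |  |
| time |  |  | 6.0 min | 3.0 min |

- south-east (time / min: product / %): 0.500: 29; 0.833: 52; 1.33: 67; 2.00: 82; 4.00: 93; 6.00: 101
- north-west (time / min: product / %): 0.417: 9; 1.33: 40; 2.00: 59; 3.00: 81; 5.00: 100; 6.00: 100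

(standard deviation of a reading: 2 percentage points)

* the winner by amount of product, in percent of the solid substrate charged; "neither" if no more than 2 percentage points parts them (beta / theta / neither)
* how much product is there at the end, in percent of the solid substrate charged: beta
* how much product is there at the end, in percent of the solid substrate charged: theta

- solid substrate is a solid; its amount is given per volume of the solution
- at the start none of the solid substrate is in solution
- at the start none of the gas phase is in solution
- what has only dissolved of solid substrate counts as not reacted

We carry one quantity. In the south-east run the unreacted part falls from 71.0% at 0.500 min to 18.0% at 2.00 min, and that gives 0.915 min⁻¹, the fractional rate: the share of what is unreacted that becomes product per minute, averaged over that stretch. It is a pseudo-first-order constant, read with the scatter of its readings, and its life is 1.09 min.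

Now the rungs, fastest first. The north-west run climbs close to a line at 0.0446 M min⁻¹, which meets zero at 0.0941 min, so we take the start-up as over sooner than one life. Theta's charge is smaller than that of the south-east run, so we let theta follow the south-east curve in percent. Beta's charge is smaller than that of the north-west run, so we take beta's unreacted amount at 3.00 min as no larger than the 0.0304 M that the north-west run reads then. Slowest are the asked times: theta gets 2.74 lives, and beta gets 2.74 after that reading.

So our theta keeps 7.21% unreacted and reaches 92.8%. Our beta keeps 1.95% and reaches 98.0%, ahead by 5.2 percentage points.

The forecast names beta, with 99% (95% to 102%) for beta and 90% (84% to 95%) for theta, holding that “in this regime the fractional conversion barely depends on charge”. Our theta stands above its figure and our beta below its figure, both inside its ranges.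

The flask gives beta, with 99.3% for beta and 92.7% for theta.

    solid substrate ⇌ starting material, rate k1*(cs1 - [starting material]) while solid is left; crystals form when [starting material] > cs1 (solubility = 0.0860 M, k = 0.0887 s⁻¹)
    catalyst + added ligand ⇌ idle complex, settled at all times (K = 30600 M⁻¹)
    starting material + dissolved gas + catalyst → catalyst + product (k = 1.75 × 10⁵ M⁻² s⁻¹)
    gas phase ⇌ dissolved gas, rate k4*(csat - [dissolved gas]) (kL = 0.362 s⁻¹)

Theta still holds 7.34% as starting material at 3.00 min, and by 30.0 min its product stands at 100%. Beta holds 11.1% of starting material at 3.00 min. The fractional rate carries that to 0.713% at 6.00 min, where the flask holds 0.732%.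

The earlier runs and the new flask come from a simulation for substances that don't exist; the scatter is artificial.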